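**Retrosynthetic overview**
1. Preacredinone A (10) ⇐ diacetate 9 by selective cleavage of the phenolic acetate.
2. 9 ⇐ aryl acetate 8 by a ketone-directed, photoenol-mediated benzylic C–H acetoxylation (the new step). It forms the CH2–OAc bond and distinguishes the ortho-methyl from the para-methyl.
3. 8 ⇐ symmetric 4-methoxy-3,5-dimethylphenol (2) + 2,6-dimethoxybenzaldehyde (4) by MOM-directed ortho-lithiation, addition and oxidation. The symmetry of 2 makes the acylation site unambiguous.
4. No rings are formed; both arenes are bought intact.

Assumption 1: the target has no stereocentre and the diaryl ketone is not a configurationally stable atropisomer, so it is achiral and needs no stereocontrol. The one stereocentre that appears (in 5, racemic) is destroyed in Step 4.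
Assumption 2: phenol 2 is made in Step 1 from the commercial boronic acid 1; if 2 is bought directly, Step 1 is skipped.

This route is a proposal and has not been run; Step 7 in particular is untested chemistry.

**Route**

Step 1
Reactants: 1, (4-methoxy-3,5-dimethylphenyl)boronic acid
Product: 2, 4-methoxy-3,5-dimethylphenol
Conditions: 30% H2O2, NaOH, THF/H2O, 0 °C → rt
Reagents that add atoms: hydrogen peroxide, OO
Why: ipso-hydroxylation of an arylboronic acid (peroxide adds to boron, 1,2-aryl shift to oxygen, hydrolysis) is general and leaves the aryl methyl ether untouched.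

Step 2
Reactants: 2, 4-methoxy-3,5-dimethylphenol
Product: 3, 2-methoxy-5-(methoxymethoxy)-1,3-dimethylbenzene
Conditions: NaH, MOMCl, THF/DMF, 0 °C → rt
Reagents that add atoms: chloromethyl methyl ether, COCCl
Why: Williamson-type O-alkylation of the phenoxide installs the MOM ether, a strong directing group for ortho-metalation.

Step 3
Reactants: 3, 2-methoxy-5-(methoxymethoxy)-1,3-dimethylbenzene; 4, 2,6-dimethoxybenzaldehyde
Product: 5, (2,6-dimethoxyphenyl)[3-methoxy-6-(methoxymethoxy)-2,4-dimethylphenyl]methanol (racemic)
Conditions: n-BuLi, TMEDA, Et2O, 0 °C → rt, 2 h; then 4, THF, −78 °C → rt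
Reagents that add atoms: none (4 is a reactant)
Why: directed ortho-metalation by OMOM gives a single aryllithium because the two ortho C–H are equivalent, and 1,2-addition to the non-enolisable aldehyde makes the hindered diaryl carbinol; the carbinol centre is racemic and removed in Step 4.

Step 4
Reactants: 5, the racemic diaryl carbinol
Product: 6, (2,6-dimethoxyphenyl)[3-methoxy-6-(methoxymethoxy)-2,4-dimethylphenyl]methanone
Conditions: Dess–Martin periodinane, NaHCO3, CH2Cl2, rt
Reagents that add atoms: none
Why: Dess–Martin oxidation of a doubly benzylic secondary alcohol is reliable for tetra-ortho-substituted benzophenones, and the bicarbonate buffer protects the MOM acetal.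

Step 5
Reactants: 6, the MOM-protected benzophenone
Product: 7, (2,6-dimethoxyphenyl)(6-hydroxy-3-methoxy-2,4-dimethylphenyl)methanone
Conditions: 3 M HCl, MeOH, 50 °C
Reagents that add atoms: none
Why: acid-catalysed acetal cleavage removes MOM; the aryl methyl ethers and the hindered, non-enolisable ketone are inert under these conditions.

Step 6
Reactants: 7, the 2-hydroxybenzophenone
Product: 8, 2-(2,6-dimethoxybenzoyl)-4-methoxy-3,5-dimethylphenyl acetate
Conditions: Ac2O, Et3N, DMAP (10 mol%), CH2Cl2, rt
Reagents that add atoms: acetic anhydride, CC(=O)OC(C)=O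
Why: DMAP-catalysed O-acylation caps the phenol, which removes the O–H···O=C hydrogen bond (no excited-state proton-transfer quenching) and deactivates the ring toward iodine(III) before the photochemical step.

Step 7
Reactants: 8, 2-(2,6-dimethoxybenzoyl)-4-methoxy-3,5-dimethylphenyl acetate
Product: 9, 3-(acetoxymethyl)-2-(2,6-dimethoxybenzoyl)-4-methoxy-5-methylphenyl acetate
Conditions: PhI(OAc)2 (1.2 equiv), hν 365 nm (LED), degassed MeCN (0.02 M), 20 °C; stop at about 80% conversion and recycle 8
Reagents that add atoms: (diacetoxyiodo)benzene, CC(=O)OI(OC(C)=O)c1ccccc1 (delivers OAc)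
Why: Proposed new method: 365 nm n,π* excitation gives the ketone triplet, which abstracts hydrogen by 1,5-HAT from the ortho-methyl only (the para-methyl cannot reach the carbonyl oxygen), the 1,4-biradical relaxes to the (E)-photoenol (a hydroxy-o-quinodimethane), and its exocyclic CH2, a vinylogous enol carbon, attacks PhI(OAc)2 with acetate delivery and loss of PhI/AcOH, re-aromatising to the benzylic acetate; the closest known reaction types are α-acetoxylation of ketone enols with PhI(OAc)2 and trapping of o-methylbenzophenone photoenols with electrophiles (dienophiles, CO2, electrophilic fluorine).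

Step 8
Reactants: 9, the diacetate
Product: 10, Preacredinone A, [2-(2,6-dimethoxybenzoyl)-3-hydroxy-6-methoxy-5-methylphenyl]methyl acetate
Conditions: NH4OAc (10 equiv), MeOH/H2O 4:1, rt
Reagents that add atoms: none
Why: chemoselective solvolysis of a phenolic acetate, since the ortho-acyl phenoxide is a far better leaving group than a primary alkoxide, so the benzylic acetate survives and the freed phenol hydrogen-bonds to the ketone.

**Compound list**
1 | (4-methoxy-3,5-dimethylphenyl)boronic acid | COc1c(C)cc(B(O)O)cc1C | starting material
2 | 4-methoxy-3,5-dimethylphenol | COc1c(C)cc(O)cc1C | intermediate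
3 | 2-methoxy-5-(methoxymethoxy)-1,3-dimethylbenzene | COCOc1cc(C)c(OC)c(C)c1 | intermediate
4 | 2,6-dimethoxybenzaldehyde | COc1cccc(OC)c1C=O | starting material
5 | (2,6-dimethoxyphenyl)[3-methoxy-6-(methoxymethoxy)-2,4-dimethylphenyl]methanol (racemic) | COCOc1cc(C)c(OC)c(C)c1C(O)c1c(OC)cccc1OC | intermediate
6 | (2,6-dimethoxyphenyl)[3-methoxy-6-(methoxymethoxy)-2,4-dimethylphenyl]methanone | COCOc1cc(C)c(OC)c(C)c1C(=O)c1c(OC)cccc1OC | intermediate
7 | (2,6-dimethoxyphenyl)(6-hydroxy-3-methoxy-2,4-dimethylphenyl)methanone | COc1cccc(OC)c1C(=O)c1c(O)cc(C)c(OC)c1C | intermediate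
8 | 2-(2,6-dimethoxybenzoyl)-4-methoxy-3,5-dimethylphenyl acetate | COc1cccc(OC)c1C(=O)c1c(OC(C)=O)cc(C)c(OC)c1C | intermediate
9 | 3-(acetoxymethyl)-2-(2,6-dimethoxybenzoyl)-4-methoxy-5-methylphenyl acetate | COc1cccc(OC)c1C(=O)c1c(OC(C)=O)cc(C)c(OC)c1COC(C)=O | intermediate
10 | Preacredinone A, [2-(2,6-dimethoxybenzoyl)-3-hydroxy-6-methoxy-5-methylphenyl]methyl acetate | COc1cccc(OC)c1C(=O)c1c(O)cc(C)c(OC)c1COC(C)=O | target

**Totals**
Total step count: 8. Longest linear sequence: 8 (1 → 10); 7 if phenol 2 is purchased.

**Three steps most likely to fail, with fallbacks**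
1. Step 7 (proposed new photoenol acetoxylation).
   - Risks: a low-lying charge-transfer or π,π* state of the electron-rich ketone could suppress HAT; 1,6-HAT from a ring-A OCH3 could give Yang cyclisation; product 9 could be acetoxylated a second time; PhI(OAc)2 could photolyse and start non-selective radical chemistry.
   - Fallback (known chemistry, different approach): abandon C–H functionalisation and carry the benzylic oxygen in as a phthalide. Make 7-hydroxy-4-methoxy-5-methylisobenzofuran-1(3H)-one by amide-directed ortho-lithiation/DMF formylation of N,N-diethyl-5-methoxy-2-(methoxymethoxy)-4-methylbenzamide, NaBH4 reduction and acid lactonisation. Open it with excess 2-lithio-1,3-dimethoxybenzene (from 1,3-dimethoxybenzene and n-BuLi) to the 2-(hydroxymethyl)benzophenone, peracetylate to 9, and rejoin at Step 8.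
2. Step 3 (ortho-lithiation and hindered addition).
   - Risks: competing lateral lithiation of the methyl groups flanking OMe; sluggish addition to the di-ortho-substituted aldehyde.
   - Fallback: reverse the polarity of the coupling. Ortho-formylate 2 (MgCl2, Et3N, paraformaldehyde) to 2-hydroxy-5-methoxy-4,6-dimethylbenzaldehyde, MOM-protect, add 2-lithio-1,3-dimethoxybenzene, then oxidise as in Step 4 to reach 6.
3. Step 8 (selective phenolic deacetylation).
   - Risk: partial loss of the benzylic acetate, after which the free hydroxymethyl ketone can close to a lactol.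
   - Fallback: remove both acetates (K2CO3, MeOH) and then acylate only the primary benzylic alcohol with a lipase (CAL-B, vinyl acetate); such enzymatic transesterification generally leaves phenols, here a hindered, hydrogen-bonded one, unacylated.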